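**Strategy.** Ring C of the 7-methoxyflavone half (unit 1) is disconnected at C2–C3 and O1–C2. C3 lies between the C4 ketone and the aryl-bearing C2 and already carries phloroglucinol ring D, so ring C unfolds into a 2-hydroxydeoxybenzoin and 4-(benzyloxy)benzoyl chloride. One operation (O-aroylation, base-driven O-to-C acyl shift, cyclodehydration) makes both bonds and closes ring C, so the crowded C3–ring D bond is never made by biaryl coupling. The precursor is a 1-(2-hydroxy-4,6-dimethoxyphenyl)-2-arylethanone whose aryl group is ring D with two benzyl ethers and a para allyl ether. Removal of that allyl group later lets the luteolin half (unit 2) grow on ring D.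

Key step: step 8

Remark on stereochemistry: the bond between C3 of unit 1 and C6 of unit 2 has four ortho substituents, and the target is drawn without axial configuration. The route therefore aims at racemic (or freely rotating) material and contains no atroposelective step.

Remark on protecting groups: benzyl protects every oxygen that ends as a free phenol, allyl protects the one ring D oxygen that must be unmasked early, and methyl protects both ring A oxygens of unit 1 (the peri one is removed selectively at the end). Compounds 12 and 19 are purchased.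

**Step 1**
Reactants: 1 2,4,6-trihydroxybenzaldehyde
Product: 2 4-(allyloxy)-2,6-dihydroxybenzaldehyde
Conditions: allyl bromide (1.0 equiv), KHCO3, DMF, 40 °C
Reagents that add atoms: allyl bromide, C=CCBr
Why: Williamson etherification; the 4-OH is the most acidic hydroxyl and the only one not hydrogen-bonded to the formyl oxygen, so a bicarbonate base and one equivalent of halide should alkylate it preferentially.

**Step 2**
Reactants: 2 4-(allyloxy)-2,6-dihydroxybenzaldehyde
Product: 3 4-(allyloxy)-2,6-bis(benzyloxy)benzaldehyde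
Conditions: BnBr (2.5 equiv), K2CO3, DMF, 60 °C
Reagents that add atoms: benzyl bromide, BrCc1ccccc1
Why: Williamson etherification under more forcing carbonate conditions should convert both hydrogen-bonded ortho hydroxyls into benzyl ethers while the aldehyde and the allyl ether stay inert.

**Step 3**
Reactants: 3 4-(allyloxy)-2,6-bis(benzyloxy)benzaldehyde
Product: 4 2-[4-(allyloxy)-2,6-bis(benzyloxy)phenyl]acetonitrile
Conditions: TosMIC, t-BuOK, DME, −40 °C; then MeOH, reflux
Reagents that add atoms: p-toluenesulfonylmethyl isocyanide (TosMIC), Cc1ccc(cc1)S(=O)(=O)C[N+]#[C-]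
Why: Van Leusen reductive cyanation; the TosMIC anion adds to the aldehyde and closes to a 4-tosyl-2-oxazoline, base opens it to an N-formyl alkenyl sulfone, and methanol removes the formyl and sulfinyl groups to leave the homologous nitrile, so no ionisable 2,4,6-trialkoxybenzyl halide is needed.

**Step 4**
Reactants: 4 2-[4-(allyloxy)-2,6-bis(benzyloxy)phenyl]acetonitrile
Product: 5 2-[4-(allyloxy)-2,6-bis(benzyloxy)phenyl]acetic acid
Conditions: KOH, EtOH/H2O, reflux; then 2 M HCl to pH 2
Reagents that add atoms: water, O; potassium hydroxide, [K+].[OH-]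
Why: Alkaline nitrile hydrolysis through the primary amide should give the arylacetic acid on acidification, and aryl benzyl and allyl ethers are stable to aqueous hydroxide.

**Step 5**
Reactants: 5 2-[4-(allyloxy)-2,6-bis(benzyloxy)phenyl]acetic acid
Product: 6 2-[4-(allyloxy)-2,6-bis(benzyloxy)phenyl]-N-methoxy-N-methylacetamide
Conditions: CDI, CH2Cl2, rt; then MeNH(OMe)·HCl, rt
Reagents that add atoms: N,O-dimethylhydroxylamine hydrochloride, CNOC.Cl
Why: Amide coupling through the acyl imidazolide should give the Weinreb amide under near-neutral conditions that leave all ethers untouched.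

**Step 6**
Reactants: 7 3,5-dimethoxyphenol
Product: 8 1,3-dimethoxy-5-(methoxymethoxy)benzene
Conditions: NaH, THF, 0 °C; MOMCl, 0 °C → rt
Reagents that add atoms: chloromethyl methyl ether, COCCl
Why: O-alkylation of the sodium phenoxide (Williamson type) installs the MOM acetal, which serves as ortho-directing group and is later removed by mild acid.

**Step 7**
Reactants: 8 1,3-dimethoxy-5-(methoxymethoxy)benzene; 6 2-[4-(allyloxy)-2,6-bis(benzyloxy)phenyl]-N-methoxy-N-methylacetamide
Product: 11 2-[4-(allyloxy)-2,6-bis(benzyloxy)phenyl]-1-(2-hydroxy-4,6-dimethoxyphenyl)ethanone, via aryllithium 9 (not isolated), via MOM-protected ketone 10 (not isolated)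
Conditions: 8 (1.5 equiv), n-BuLi (1.4 equiv), TMEDA, THF, 0 °C; add 6, −78 → 0 °C; then 3 M HCl, MeOH, 50 °C
Reagents that add atoms: none
Why: Directed ortho-metalation followed by Weinreb ketone synthesis; the MOM ether should direct n-BuLi to either of the two equivalent carbons between OMOM and OMe, the aryllithium adds only once because the chelated tetrahedral adduct survives until the acidic quench, and warm methanolic HCl then cleaves the MOM acetal without harming benzyl or allyl ethers (excess aryllithium means that any amide lost to α-deprotonation is simply recovered).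

**Step 8**
Reactants: 11 2-[4-(allyloxy)-2,6-bis(benzyloxy)phenyl]-1-(2-hydroxy-4,6-dimethoxyphenyl)ethanone; 12 4-(benzyloxy)benzoyl chloride
Product: 15 3-[4-(allyloxy)-2,6-bis(benzyloxy)phenyl]-2-[4-(benzyloxy)phenyl]-5,7-dimethoxy-4H-chromen-4-one, via O-aroyl ester 13 (not isolated), via 1,3-diketone 14 (not isolated)
Conditions: 12 (1.3 equiv), K2CO3 (5 equiv), dry acetone, reflux
Reagents that add atoms: none
Why: K2CO3 first O-aroylates the phenol to ester 13, then forms the ketone enolate at the doubly activated benzylic CH2, which attacks the ester carbonyl through a six-membered transition state so that the aroyl group moves from oxygen to carbon and C2–C3 forms (diketone 14). The phenoxide released by this shift adds to the new aryl ketone in a 6-exo-trig closure and the hemiketal loses water, which forms O1–C2 and closes ring C as the pyranone. The closest known chemistry is the Baker–Venkataraman rearrangement run in one pot with Kostanecki-type cyclodehydration, as used to convert 2-hydroxydeoxybenzoins into 2,3-diarylchromones. No stereocentre is created, because the only sp3 carbon of 14 becomes the sp2 C3 of the chromone. The step needs acylation at carbon over oxygen and a single site of ring closure: the O-to-C shift is driven thermodynamically by the stabilised diketone enolate and then by the aromatic pyranone, and the only free hydroxyl is the phenol ortho to the ketone, all other oxygens being ethers. Crowding at C3 by the 2,6-bis(benzyloxy)aryl group should be tolerated because the C–C bond forms intramolecularly from an unhindered aroyl group.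

**Step 9**
Reactants: 15 3-[4-(allyloxy)-2,6-bis(benzyloxy)phenyl]-2-[4-(benzyloxy)phenyl]-5,7-dimethoxy-4H-chromen-4-one
Product: 16 3-[2,6-bis(benzyloxy)-4-hydroxyphenyl]-2-[4-(benzyloxy)phenyl]-5,7-dimethoxy-4H-chromen-4-one
Conditions: Pd(PPh3)4 (5 mol %), morpholine, THF, rt
Reagents that add atoms: none
Why: Tsuji–Trost-type deallylation; zerovalent palladium ionises the aryl allyl ether to a π-allyl complex that morpholine captures, which frees the ring D phenol while benzyl ethers, methyl ethers and the chromone remain untouched.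

**Step 10**
Reactants: 16 3-[2,6-bis(benzyloxy)-4-hydroxyphenyl]-2-[4-(benzyloxy)phenyl]-5,7-dimethoxy-4H-chromen-4-one
Product: 18 3-[3-acetyl-2,6-bis(benzyloxy)-4-hydroxyphenyl]-2-[4-(benzyloxy)phenyl]-5,7-dimethoxy-4H-chromen-4-one, via difluoroboron chelate 17 (not isolated)
Conditions: Ac2O (1.5 equiv), BF3·OEt2 (3 equiv), CH2Cl2, 0 °C → rt; then aq. NaOAc, MeOH, 50 °C
Reagents that add atoms: acetic anhydride, CC(=O)OC(C)=O
Why: Friedel–Crafts acetylation of a phloroglucinol-type phenol; the two equivalent ring D carbons between OH and OBn are the only free positions of that ring and should be the most nucleophilic sites because BF3 bound to the chromone carbonyl deactivates ring A, the product is held as chelate 17 until the acetate work-up, and aryl benzyl ethers tolerate BF3·OEt2 at room temperature.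

**Step 11**
Reactants: 18 3-[3-acetyl-2,6-bis(benzyloxy)-4-hydroxyphenyl]-2-[4-(benzyloxy)phenyl]-5,7-dimethoxy-4H-chromen-4-one; 19 3,4-bis(benzyloxy)benzaldehyde
Product: 20 3-{2,6-bis(benzyloxy)-3-[(E)-3-[3,4-bis(benzyloxy)phenyl]prop-2-enoyl]-4-hydroxyphenyl}-2-[4-(benzyloxy)phenyl]-5,7-dimethoxy-4H-chromen-4-one
Conditions: KOH (aq.), EtOH/THF, rt
Reagents that add atoms: none
Why: Claisen–Schmidt condensation; the methyl ketone enolate adds to the non-enolisable aldehyde and the aldol dehydrates by an E1cB pathway to the thermodynamically favoured (E)-chalcone.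

**Step 12**
Reactants: 20 the (E)-chalcone of step 11
Product: 21 5,7-bis(benzyloxy)-2-[3,4-bis(benzyloxy)phenyl]-6-{2-[4-(benzyloxy)phenyl]-5,7-dimethoxy-4-oxo-4H-chromen-3-yl}-4H-chromen-4-one
Conditions: I2 (10 mol %), DMSO, 120 °C
Reagents that add atoms: none
Why: Oxidative cyclisation of a 2'-hydroxychalcone; the single free phenol adds to the enone β-carbon (6-endo-trig oxa-Michael) and iodine, regenerated by DMSO, dehydrogenates the flavanone, so the pyranone of unit 2 closes through the oxygen para to the inter-flavone bond and fixes the C6 linkage.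

**Step 13**
Reactants: 21 the penta-O-benzyl di-O-methyl biflavone of step 12
Product: 22 2-(3,4-dihydroxyphenyl)-5,7-dihydroxy-6-[5-hydroxy-2-(4-hydroxyphenyl)-7-methoxy-4-oxo-4H-chromen-3-yl]-4H-chromen-4-one (target)
Conditions: BCl3, C6HMe5, CH2Cl2, −78 → 0 °C; MeOH quench
Reagents that add atoms: none
Why: Lewis-acid ether cleavage; BCl3 with pentamethylbenzene as benzyl-cation scavenger should remove all five benzyl ethers at low temperature, and on warming the boron chelate between the C4 carbonyl and the peri C5 oxygen of unit 1 delivers chloride to that methyl group only, so the unchelated 7-OMe survives.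

**Compound list**

1 | 2,4,6-trihydroxybenzaldehyde | O=Cc1c(O)cc(O)cc1O | starting material
2 | 4-(allyloxy)-2,6-dihydroxybenzaldehyde | O=Cc1c(O)cc(OCC=C)cc1O | intermediate
3 | 4-(allyloxy)-2,6-bis(benzyloxy)benzaldehyde | O=Cc1c(OCc2ccccc2)cc(OCC=C)cc1OCc1ccccc1 | intermediate
4 | 2-[4-(allyloxy)-2,6-bis(benzyloxy)phenyl]acetonitrile | N#CCc1c(OCc2ccccc2)cc(OCC=C)cc1OCc1ccccc1 | intermediate
5 | 2-[4-(allyloxy)-2,6-bis(benzyloxy)phenyl]acetic acid | OC(=O)Cc1c(OCc2ccccc2)cc(OCC=C)cc1OCc1ccccc1 | intermediate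
6 | 2-[4-(allyloxy)-2,6-bis(benzyloxy)phenyl]-N-methoxy-N-methylacetamide | CON(C)C(=O)Cc1c(OCc2ccccc2)cc(OCC=C)cc1OCc1ccccc1 | intermediate
7 | 3,5-dimethoxyphenol | COc1cc(O)cc(OC)c1 | starting material
8 | 1,3-dimethoxy-5-(methoxymethoxy)benzene | COCOc1cc(OC)cc(OC)c1 | intermediate
9 | [2,4-dimethoxy-6-(methoxymethoxy)phenyl]lithium | [Li]c1c(OC)cc(OC)cc1OCOC | intermediate (not isolated)
10 | 2-[4-(allyloxy)-2,6-bis(benzyloxy)phenyl]-1-[2,4-dimethoxy-6-(methoxymethoxy)phenyl]ethanone | COCOc1cc(OC)cc(OC)c1C(=O)Cc1c(OCc2ccccc2)cc(OCC=C)cc1OCc1ccccc1 | intermediate (not isolated)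
11 | 2-[4-(allyloxy)-2,6-bis(benzyloxy)phenyl]-1-(2-hydroxy-4,6-dimethoxyphenyl)ethanone | COc1cc(O)c(C(=O)Cc2c(OCc3ccccc3)cc(OCC=C)cc2OCc2ccccc2)c(OC)c1 | intermediate
12 | 4-(benzyloxy)benzoyl chloride | O=C(Cl)c1ccc(OCc2ccccc2)cc1 | starting material
13 | 2-{[4-(allyloxy)-2,6-bis(benzyloxy)phenyl]acetyl}-3,5-dimethoxyphenyl 4-(benzyloxy)benzoate | COc1cc(OC(=O)c2ccc(OCc3ccccc3)cc2)c(C(=O)Cc2c(OCc3ccccc3)cc(OCC=C)cc2OCc2ccccc2)c(OC)c1 | intermediate (not isolated)
14 | 2-[4-(allyloxy)-2,6-bis(benzyloxy)phenyl]-1-[4-(benzyloxy)phenyl]-3-(2-hydroxy-4,6-dimethoxyphenyl)propane-1,3-dione (racemic, enolisable at C2) | COc1cc(O)c(C(=O)C(C(=O)c2ccc(OCc3ccccc3)cc2)c2c(OCc3ccccc3)cc(OCC=C)cc2OCc2ccccc2)c(OC)c1 | intermediate (not isolated)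
15 | 3-[4-(allyloxy)-2,6-bis(benzyloxy)phenyl]-2-[4-(benzyloxy)phenyl]-5,7-dimethoxy-4H-chromen-4-one | COc1cc(OC)c2c(=O)c(-c3c(OCc4ccccc4)cc(OCC=C)cc3OCc3ccccc3)c(-c3ccc(OCc4ccccc4)cc3)oc2c1 | intermediate
16 | 3-[2,6-bis(benzyloxy)-4-hydroxyphenyl]-2-[4-(benzyloxy)phenyl]-5,7-dimethoxy-4H-chromen-4-one | COc1cc(OC)c2c(=O)c(-c3c(OCc4ccccc4)cc(O)cc3OCc3ccccc3)c(-c3ccc(OCc4ccccc4)cc3)oc2c1 | intermediate
17 | O,O-difluoroboron chelate of 18 (BF2 bridging the ring D phenolate oxygen and the acetyl oxygen) | CC1=[O+][B-](F)(F)Oc2cc(OCc3ccccc3)c(-c3c(-c4ccc(OCc5ccccc5)cc4)oc4cc(OC)cc(OC)c4c3=O)c(OCc3ccccc3)c12 | intermediate (not isolated)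
18 | 3-[3-acetyl-2,6-bis(benzyloxy)-4-hydroxyphenyl]-2-[4-(benzyloxy)phenyl]-5,7-dimethoxy-4H-chromen-4-one | COc1cc(OC)c2c(=O)c(-c3c(OCc4ccccc4)cc(O)c(C(C)=O)c3OCc3ccccc3)c(-c3ccc(OCc4ccccc4)cc3)oc2c1 | intermediate
19 | 3,4-bis(benzyloxy)benzaldehyde | O=Cc1ccc(OCc2ccccc2)c(OCc2ccccc2)c1 | starting material
20 | 3-{2,6-bis(benzyloxy)-3-[(E)-3-[3,4-bis(benzyloxy)phenyl]prop-2-enoyl]-4-hydroxyphenyl}-2-[4-(benzyloxy)phenyl]-5,7-dimethoxy-4H-chromen-4-one | COc1cc(OC)c2c(=O)c(-c3c(OCc4ccccc4)cc(O)c(C(=O)/C=C/c4ccc(OCc5ccccc5)c(OCc5ccccc5)c4)c3OCc3ccccc3)c(-c3ccc(OCc4ccccc4)cc3)oc2c1 | intermediate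
21 | 5,7-bis(benzyloxy)-2-[3,4-bis(benzyloxy)phenyl]-6-{2-[4-(benzyloxy)phenyl]-5,7-dimethoxy-4-oxo-4H-chromen-3-yl}-4H-chromen-4-one | COc1cc(OC)c2c(=O)c(-c3c(OCc4ccccc4)cc4oc(-c5ccc(OCc6ccccc6)c(OCc6ccccc6)c5)cc(=O)c4c3OCc3ccccc3)c(-c3ccc(OCc4ccccc4)cc3)oc2c1 | intermediate
22 | 2-(3,4-dihydroxyphenyl)-5,7-dihydroxy-6-[5-hydroxy-2-(4-hydroxyphenyl)-7-methoxy-4-oxo-4H-chromen-3-yl]-4H-chromen-4-one | COc1cc(O)c2c(=O)c(-c3c(O)cc4oc(-c5ccc(O)c(O)c5)cc(=O)c4c3O)c(-c3ccc(O)cc3)oc2c1 | target

**Step count.** Total: 13 steps. Longest linear sequence: 12 steps (steps 1–5 and 7–13, from compound 1).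

**Steps most likely to fail**

Step 8. The acyl shift onto the crowded benzylic carbon may stall at the O-aroyl ester, which would revert to 11 on work-up, or the diketone may not dehydrate. The fallback sets out from 11 and makes C2–C3 by aldol chemistry instead. Condensation of 11 with commercial 4-(benzyloxy)benzaldehyde (piperidine, toluene, reflux with water removal) is a Knoevenagel reaction followed by oxa-Michael ring closure. It should give trans-3-[4-(allyloxy)-2,6-bis(benzyloxy)phenyl]-2-[4-(benzyloxy)phenyl]-5,7-dimethoxychroman-4-one F1 as the racemate. Dehydrogenation with catalytic I2 in DMSO at 110 °C then removes both stereocentres and comes back to the route at 15.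

Step 7. Metalation may occur in part between the two methoxy groups, and the hindered aryllithium may deprotonate the α-CH2 of the amide instead of adding to it. The fallback sets out from aldehyde 3 and bypasses steps 3 to 7. Commercial 2-hydroxy-4,6-dimethoxybenzaldehyde, which fixes the ring A pattern, is converted with NaH and MOMCl into 2,4-dimethoxy-6-(methoxymethoxy)benzaldehyde F2. A Kabachnik–Fields reaction with aniline and diphenyl phosphite should give diphenyl {anilino[2,4-dimethoxy-6-(methoxymethoxy)phenyl]methyl}phosphonate F3. Horner–Wadsworth–Emmons-type olefination of 3 with the anion of F3 (Cs2CO3, THF/i-PrOH, rt) should give N-{2-[4-(allyloxy)-2,6-bis(benzyloxy)phenyl]-1-[2,4-dimethoxy-6-(methoxymethoxy)phenyl]ethenyl}aniline F4. Warm methanolic HCl then hydrolyses the enamine and the MOM acetal together and comes back to the route at 11.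

Step 10. The phenol may be acetylated at oxygen without migration to carbon, or the Lewis acid may cleave the benzyl ether next to the new ketone. The fallback sets out from 16 and uses no Lewis acid. Iodination with N-iodosuccinimide (1.0 equiv, DMF, 0 °C) should occur on the phenol ring and give 3-[2,6-bis(benzyloxy)-4-hydroxy-3-iodophenyl]-2-[4-(benzyloxy)phenyl]-5,7-dimethoxy-4H-chromen-4-one F5. Stille coupling with tributyl(1-ethoxyvinyl)stannane (PdCl2(PPh3)2, dioxane, 90 °C) should give 3-[2,6-bis(benzyloxy)-3-(1-ethoxyvinyl)-4-hydroxyphenyl]-2-[4-(benzyloxy)phenyl]-5,7-dimethoxy-4H-chromen-4-one F6. Hydrolysis of the enol ether with 1 M HCl in THF comes back to the route at 18.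

**Further compounds**

F1 | step 8 | trans-3-[4-(allyloxy)-2,6-bis(benzyloxy)phenyl]-2-[4-(benzyloxy)phenyl]-5,7-dimethoxychroman-4-one (racemic, one enantiomer drawn) | COc1cc(OC)c2C(=O)[C@@H](c3c(OCc4ccccc4)cc(OCC=C)cc3OCc3ccccc3)[C@H](c3ccc(OCc4ccccc4)cc3)Oc2c1
F2 | step 7 | 2,4-dimethoxy-6-(methoxymethoxy)benzaldehyde | COCOc1cc(OC)cc(OC)c1C=O
F3 | step 7 | diphenyl {anilino[2,4-dimethoxy-6-(methoxymethoxy)phenyl]methyl}phosphonate (racemic) | COCOc1cc(OC)cc(OC)c1C(Nc1ccccc1)P(=O)(Oc1ccccc1)Oc1ccccc1
F4 | step 7 | N-{2-[4-(allyloxy)-2,6-bis(benzyloxy)phenyl]-1-[2,4-dimethoxy-6-(methoxymethoxy)phenyl]ethenyl}aniline (alkene geometry not defined) | COCOc1cc(OC)cc(OC)c1C(Nc1ccccc1)=Cc1c(OCc2ccccc2)cc(OCC=C)cc1OCc1ccccc1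
F5 | step 10 | 3-[2,6-bis(benzyloxy)-4-hydroxy-3-iodophenyl]-2-[4-(benzyloxy)phenyl]-5,7-dimethoxy-4H-chromen-4-one | COc1cc(OC)c2c(=O)c(-c3c(OCc4ccccc4)cc(O)c(I)c3OCc3ccccc3)c(-c3ccc(OCc4ccccc4)cc3)oc2c1
F6 | step 10 | 3-[2,6-bis(benzyloxy)-3-(1-ethoxyvinyl)-4-hydroxyphenyl]-2-[4-(benzyloxy)phenyl]-5,7-dimethoxy-4H-chromen-4-one | COc1cc(OC)c2c(=O)c(-c3c(OCc4ccccc4)cc(O)c(C(=C)OCC)c3OCc3ccccc3)c(-c3ccc(OCc4ccccc4)cc3)oc2c1
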